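**Strategy**

The molecule is cut at the diaryl ether: the O–C1′ bond and the C6′–O bond of ring B are made together. Ring B carries three adjacent oxygens (ether O on C1′, hydroxyls on C6′ and C5′) beside an unsubstituted C2′; the key step exploits this by turning a 1′-fluoro-5′-(MOM-oxy) arene into the C6′≡C1′ aryne, whose C5′ oxygen steers the ring A phenoxide to C1′ and leaves a C6′ carbanion that is borylated and oxidised to the central hydroxyl in the same flask. The two precursors, a ring A mono-MOM catechol and the ring B fluoroarene, each already hold their enantiopure quaternary side chain, set by copper–NHC-catalysed SN2′ arylation of farnesyl diethyl phosphate.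

Key step: step 9

**Remarks and assumptions**

- Ring B locants: C1′ (ether oxygen), C2′ (H), C3′ (side chain), C4′ (H), C5′ (outer OH), C6′ (central OH). MOM = methoxymethyl; TIPS = tri(propan-2-yl)silyl.
- Reading the target with priorities aryl > vinyl > CH2 > CH3, the ring A side chain is (3R) and the ring B side chain is (3S). The two quaternary centres therefore have opposite absolute configuration and need antipodal ligands.
- L is a sulfonate-bearing chiral N-heterocyclic carbene of the 4,5-diphenylimidazolin-2-ylidene class with an N-(2-sulfonatoaryl) arm, used as its silver carbene complex Ag2(L)2. It is assumed that the sense of aryl delivery follows the ligand configuration, as for the lower homologue geranyl phosphate. L is defined as the antipode that gives the (3R) centre and ent-L as the one that gives (3S). The assignment would be verified on the first batch by chiral HPLC.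
- The ring A phenol is built from 4-bromo-2-hydroxybenzaldehyde and not from its 5-bromo isomer. The MOM acetal is then in place before the second catechol oxygen is unveiled, so no silyl group can migrate between the two oxygens.

**Route**

Step 1
Reactants: 1 (2E,6E)-farnesol
Product: 2 diethyl (2E,6E)-3,7,11-trimethyldodeca-2,6,10-trien-1-yl phosphate (farnesyl diethyl phosphate)
Conditions: (EtO)2P(O)Cl, Et3N, DMAP (cat.), CH2Cl2, 0 °C → rt
Reagents that add atoms: diethyl chlorophosphate, CCOP(=O)(Cl)OCC
Why: Phosphorylation of a primary allylic alcohol (nucleophilic substitution at phosphorus under amine/DMAP catalysis) is routine and leaves both E-alkenes untouched.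

Step 2
Reactants: 3 3-bromo-5-fluorophenol
Product: 4 1-bromo-3-fluoro-5-(methoxymethoxy)benzene
Conditions: MOMCl, i-Pr2NEt, CH2Cl2, 0 °C → rt
Reagents that add atoms: chloromethyl methyl ether (MOMCl), COCCl
Why: O-Alkylation of the phenol with the chloromethyl ether (acetal protection, Williamson type) proceeds with a hindered amine as HCl scavenger, and the aryl C–F and C–Br bonds are inert.

Step 3
Reactants: 4 1-bromo-3-fluoro-5-(methoxymethoxy)benzene; 2 farnesyl diethyl phosphate
Product: 7 1-fluoro-3-(methoxymethoxy)-5-[(3S,6E)-3,7,11-trimethyldodeca-1,6,10-trien-3-yl]benzene, via aryllithium 5 (not isolated), via arylaluminium 6 (not isolated)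
Conditions: 4 (1.5 equiv), n-BuLi, Et2O, −78 °C; Et2AlCl, −78 °C → rt; 2 (1.0 equiv), CuCl2·2H2O (2 mol %), Ag2(ent-L)2 (1 mol %), THF, −30 °C; aq. potassium sodium tartrate
Reagents that add atoms: none
Why: Bromine–lithium exchange and lithium-to-aluminium transmetalation give an aryl(diethyl)aluminium from which the copper–NHC catalyst transfers aryl, not ethyl, to C3 of the E-allylic phosphate in an enantioselective SN2′ allylic substitution, the chiral sulfonate-bridged carbene ent-L fixing the face of attack and hence the (S) quaternary centre, while lithium meta to fluorine cannot give an aryne at this stage.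

Step 4
Reactants: 8 4-bromo-2-hydroxybenzaldehyde
Product: 9 4-bromo-2-(methoxymethoxy)benzaldehyde
Conditions: MOMCl, i-Pr2NEt, CH2Cl2, 0 °C → rt
Reagents that add atoms: chloromethyl methyl ether (MOMCl), COCCl
Why: Acetal protection of the acidic salicylaldehyde hydroxyl (O-alkylation) places the MOM group on the oxygen that ends up meta to the side chain.

Step 5
Reactants: 9 4-bromo-2-(methoxymethoxy)benzaldehyde
Product: 11 4-bromo-2-(methoxymethoxy)phenol, via aryl formate 10 (not isolated)
Conditions: mCPBA, CH2Cl2, 0 °C → rt; aq. NaHCO3 wash; then K2CO3 (cat.), MeOH, rt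
Reagents that add atoms: 3-chloroperbenzoic acid (mCPBA), O=C(OO)c1cccc(Cl)c1
Why: In this Baeyer–Villiger (Dakin-type) oxidation the electron-rich ortho-alkoxyaryl group migrates in the Criegee adduct, and mild base-catalysed methanolysis of the aryl formate frees the phenol para to bromine without touching the MOM acetal.

Step 6
Reactants: 11 4-bromo-2-(methoxymethoxy)phenol
Product: 12 [4-bromo-2-(methoxymethoxy)phenoxy]tri(propan-2-yl)silane
Conditions: TIPSCl, imidazole, DMF, rt
Reagents that add atoms: chlorotri(propan-2-yl)silane (TIPSCl), CC(C)[Si](Cl)(C(C)C)C(C)C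
Why: Imidazole-promoted O-silylation gives a bulky aryl silyl ether that withstands organolithium and organoaluminium reagents and is later removed by fluoride without affecting MOM.

Step 7
Reactants: 12 [4-bromo-2-(methoxymethoxy)phenoxy]tri(propan-2-yl)silane; 2 farnesyl diethyl phosphate
Product: 15 {2-(methoxymethoxy)-4-[(3R,6E)-3,7,11-trimethyldodeca-1,6,10-trien-3-yl]phenoxy}tri(propan-2-yl)silane, via aryllithium 13 (not isolated), via arylaluminium 14 (not isolated)
Conditions: 12 (1.3 equiv), n-BuLi, THF, −78 °C; Et2AlCl, −78 °C → rt; 2 (1.0 equiv), CuCl2·2H2O (2 mol %), Ag2(L)2 (1 mol %), THF, −30 °C; aq. potassium sodium tartrate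
Reagents that add atoms: none
Why: The same copper–NHC-catalysed enantioselective SN2′ allylic substitution with an aryl(diethyl)aluminium is used, now with the antipodal carbene L so that the aryl group is delivered to the opposite face of C3 and the (R) quaternary centre results.

Step 8
Reactants: 15 the TIPS ether from step 7
Product: 16 2-(methoxymethoxy)-4-[(3R,6E)-3,7,11-trimethyldodeca-1,6,10-trien-3-yl]phenol
Conditions: TBAF, THF, 0 °C; H2O
Reagents that add atoms: none
Why: Fluoride-induced desilylation (Si–F bond formation) cleaves the aryl silyl ether selectively and leaves the MOM acetal, the three alkenes and the quaternary centre unchanged.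

Step 9
Reactants: 16 2-(methoxymethoxy)-4-[(3R,6E)-3,7,11-trimethyldodeca-1,6,10-trien-3-yl]phenol; 7 1-fluoro-3-(methoxymethoxy)-5-[(3S,6E)-3,7,11-trimethyldodeca-1,6,10-trien-3-yl]benzene
Product: 22 2-(methoxymethoxy)-6-{2-(methoxymethoxy)-4-[(3R,6E)-3,7,11-trimethyldodeca-1,6,10-trien-3-yl]phenoxy}-4-[(3S,6E)-3,7,11-trimethyldodeca-1,6,10-trien-3-yl]phenol (bis-MOM ether of the target, central C6′ hydroxyl free), via potassium phenoxide 17 (not isolated), via C6′-lithio fluoroarene 18 (not isolated), via aryne 19 (not isolated), via C6′-potassio diaryl ether 20 (not isolated), via potassium aryltrimethoxyborate 21 (not isolated)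
Conditions: 16 (2.5 equiv), KH, 18-crown-6, THF, 0 °C; separately 7 (1.0 equiv), LiTMP (lithium 2,2,6,6-tetramethylpiperidide, from n-BuLi and 2,2,6,6-tetramethylpiperidine), THF, −78 °C; combine at −78 °C, warm slowly to −20 °C; B(OMe)3 (excess), −78 °C → rt; NaBO3·4H2O, THF/H2O, rt; unreacted 16 recovered
Reagents that add atoms: sodium perborate tetrahydrate (NaBO3·4H2O, source of the C6′ oxygen), [Na+].[Na+].O[B-]1(O)OO[B-](O)(O)OO1
Why: Proposed new method: LiTMP removes the C6′ hydrogen flanked by fluorine and the MOM-oxy group, and on warming the ortho-lithio fluoroarene 18 loses LiF to give the 5′-alkoxy aryne 19 (C6′≡C1′); phenoxide 17 adds through oxygen at C1′, the C6′ anion 20 is captured by B(OMe)3 as borate 21, and perborate oxidation (1,2-aryl shift from boron to oxygen) installs the hydroxyl. The closest known chemistry is the regioselective addition of nucleophiles to 3-alkoxyarynes made by ortho-lithiation of 3-halophenol ethers, the O-arylation of phenols by arynes, and the electrophilic quench of the ortho-metalated adduct in aryne three-component couplings; new is the union of a phenoxide nucleophile with a borate/oxidation quench on such a fluoroarene. No ring is closed and no stereocentre is formed, and both quaternary centres are remote, bear no acidic hydrogen and stay untouched. The step needs attack at C1′ and not at C6′, which the inductively withdrawing C5′ oxygen secures by making the meta aryne carbon the electrophilic one and by stabilising the resulting anion between two oxygens. It also needs O- and not C-arylation of the phenoxide, favoured by the potassium/18-crown-6 ion pair, and phenoxide addition in preference to addition of 18 to the aryne, favoured by the 2.5-fold excess of 17 and the slow unimolecular release of 19. Any adduct protonated before borylation can be returned to the same sequence by directed ortho-lithiation, since C6′ is also the site a second metalation would choose.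

Step 10
Reactants: 22 the bis-MOM ether from step 9
Product: 23 3-{2-hydroxy-4-[(3R,6E)-3,7,11-trimethyldodeca-1,6,10-trien-3-yl]phenoxy}-5-[(3S,6E)-3,7,11-trimethyldodeca-1,6,10-trien-3-yl]benzene-1,2-diol (target)
Conditions: HCl (0.5 M in MeOH), degassed MeOH/THF, rt, under argon
Reagents that add atoms: none
Why: Acid-catalysed transacetalisation to methanol (acetal cleavage through an oxocarbenium ion) removes both MOM groups under dilute acid at room temperature, where the trisubstituted alkenes and the quaternary centres are expected to survive and no alkene lies ortho to a phenol for chroman formation.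

**Compound list**

1 | (2E,6E)-farnesol | CC(C)=CCC/C(C)=C/CC/C(C)=C/CO | starting material
2 | diethyl (2E,6E)-3,7,11-trimethyldodeca-2,6,10-trien-1-yl phosphate | CC(C)=CCC/C(C)=C/CC/C(C)=C/COP(=O)(OCC)OCC | intermediate
3 | 3-bromo-5-fluorophenol | Oc1cc(F)cc(Br)c1 | starting material
4 | 1-bromo-3-fluoro-5-(methoxymethoxy)benzene | COCOc1cc(F)cc(Br)c1 | intermediate
5 | 3-fluoro-5-(methoxymethoxy)phenyllithium | [Li]c1cc(F)cc(OCOC)c1 | intermediate
6 | diethyl[3-fluoro-5-(methoxymethoxy)phenyl]aluminium | CC[Al](CC)c1cc(F)cc(OCOC)c1 | intermediate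
7 | 1-fluoro-3-(methoxymethoxy)-5-[(3S,6E)-3,7,11-trimethyldodeca-1,6,10-trien-3-yl]benzene | COCOc1cc(F)cc([C@](C)(C=C)CC/C=C(\C)CCC=C(C)C)c1 | intermediate
8 | 4-bromo-2-hydroxybenzaldehyde | O=Cc1ccc(Br)cc1O | starting material
9 | 4-bromo-2-(methoxymethoxy)benzaldehyde | COCOc1cc(Br)ccc1C=O | intermediate
10 | 4-bromo-2-(methoxymethoxy)phenyl formate | COCOc1cc(Br)ccc1OC=O | intermediate
11 | 4-bromo-2-(methoxymethoxy)phenol | COCOc1cc(Br)ccc1O | intermediate
12 | [4-bromo-2-(methoxymethoxy)phenoxy]tri(propan-2-yl)silane | COCOc1cc(Br)ccc1O[Si](C(C)C)(C(C)C)C(C)C | intermediate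
13 | 3-(methoxymethoxy)-4-[tri(propan-2-yl)silyloxy]phenyllithium | COCOc1cc([Li])ccc1O[Si](C(C)C)(C(C)C)C(C)C | intermediate
14 | diethyl{3-(methoxymethoxy)-4-[tri(propan-2-yl)silyloxy]phenyl}aluminium | CC[Al](CC)c1ccc(O[Si](C(C)C)(C(C)C)C(C)C)c(OCOC)c1 | intermediate
15 | {2-(methoxymethoxy)-4-[(3R,6E)-3,7,11-trimethyldodeca-1,6,10-trien-3-yl]phenoxy}tri(propan-2-yl)silane | C=C[C@@](C)(CC/C=C(\C)CCC=C(C)C)c1ccc(O[Si](C(C)C)(C(C)C)C(C)C)c(OCOC)c1 | intermediate
16 | 2-(methoxymethoxy)-4-[(3R,6E)-3,7,11-trimethyldodeca-1,6,10-trien-3-yl]phenol | C=C[C@@](C)(CC/C=C(\C)CCC=C(C)C)c1ccc(O)c(OCOC)c1 | intermediate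
17 | potassium 2-(methoxymethoxy)-4-[(3R,6E)-3,7,11-trimethyldodeca-1,6,10-trien-3-yl]phenoxide | C=C[C@@](C)(CC/C=C(\C)CCC=C(C)C)c1ccc([O-])c(OCOC)c1.[K+] | intermediate
18 | 2-fluoro-6-(methoxymethoxy)-4-[(3S,6E)-3,7,11-trimethyldodeca-1,6,10-trien-3-yl]phenyllithium | COCOc1cc([C@](C)(C=C)CC/C=C(\C)CCC=C(C)C)cc(F)c1[Li] | intermediate
19 | 3-(methoxymethoxy)-5-[(3S,6E)-3,7,11-trimethyldodeca-1,6,10-trien-3-yl]-1,2-didehydrobenzene (aryne C6′≡C1′) | COCOC1=CC([C@](C)(C=C)CC/C=C(\C)CCC=C(C)C)=CC#C1 | intermediate
20 | C6′-potassio adduct of 22 (potassium in place of the central hydroxyl; counter-ion may in part be lithium) | C=C[C@@](C)(CC/C=C(\C)CCC=C(C)C)c1ccc(Oc2cc([C@](C)(C=C)CC/C=C(\C)CCC=C(C)C)cc(OCOC)c2[K])c(OCOC)c1 | intermediate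
21 | potassium trimethoxy(aryl)borate (B(OMe)3 unit on C6′ in place of the central hydroxyl of 22) | C=C[C@@](C)(CC/C=C(\C)CCC=C(C)C)c1ccc(Oc2cc([C@](C)(C=C)CC/C=C(\C)CCC=C(C)C)cc(OCOC)c2[B-](OC)(OC)OC)c(OCOC)c1.[K+] | intermediate
22 | 2-(methoxymethoxy)-6-{2-(methoxymethoxy)-4-[(3R,6E)-3,7,11-trimethyldodeca-1,6,10-trien-3-yl]phenoxy}-4-[(3S,6E)-3,7,11-trimethyldodeca-1,6,10-trien-3-yl]phenol | C=C[C@@](C)(CC/C=C(\C)CCC=C(C)C)c1ccc(Oc2cc([C@](C)(C=C)CC/C=C(\C)CCC=C(C)C)cc(OCOC)c2O)c(OCOC)c1 | intermediate
23 | 3-{2-hydroxy-4-[(3R,6E)-3,7,11-trimethyldodeca-1,6,10-trien-3-yl]phenoxy}-5-[(3S,6E)-3,7,11-trimethyldodeca-1,6,10-trien-3-yl]benzene-1,2-diol | C=C[C@@](C)(CC/C=C(\C)CCC=C(C)C)c1ccc(Oc2cc([C@](C)(C=C)CC/C=C(\C)CCC=C(C)C)cc(O)c2O)c(O)c1 | target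

**Totals and risks**

Total step count: 10. Longest linear sequence: 7 steps (steps 4 to 10, from 8 to 23).

Steps most likely to fail:

1. Step 9. The ortho-lithio fluoroarene may add to the aryne faster than the phenoxide does (biaryl formation), the phenoxide may be arylated at carbon, or the C6′ anion may be protonated before it is borylated. The fallback uses known chemistry only, sets out from 2 and 16 and returns at 22.
   - 3,5-Dibromophenol F1 would be protected (MOMCl, i-Pr2NEt, CH2Cl2) as 1,3-dibromo-5-(methoxymethoxy)benzene F2.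
   - Single bromine–lithium exchange (n-BuLi, Et2O, −78 °C) would give 3-bromo-5-(methoxymethoxy)phenyllithium F3, and Et2AlCl would convert it into [3-bromo-5-(methoxymethoxy)phenyl]diethylaluminium F4.
   - Copper–NHC SN2′ arylation of 2 under the conditions of step 3 would give 1-bromo-3-(methoxymethoxy)-5-[(3S,6E)-3,7,11-trimethyldodeca-1,6,10-trien-3-yl]benzene F5.
   - Ullmann ether coupling of F5 with 16 (CuI, picolinic acid, K3PO4, DMSO, 90 °C) should give the diaryl ether lacking the central hydroxyl F6.
   - Directed ortho-lithiation between the two ring B oxygens (n-BuLi, THF, −78 → 0 °C) would give the C6′-lithio diaryl ether F7, B(OMe)3 the lithium aryltrimethoxyborate F8, and NaBO3·4H2O oxidation would deliver 22.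

2. Step 3. Proton transfer within the aryllithium may move lithium to the position between fluorine and the MOM-oxy group, with loss of LiF, before transmetalation is complete. Facial or SN2′ selectivity may also be insufficient with this electron-poor aryl group. The fallback sets out from 4 and 2 and returns at 7, and avoids the organolithium altogether.
   - Miyaura borylation of 4 (bis(neopentyl glycolato)diboron, PdCl2(dppf), KOAc, dioxane, 80 °C) would give 2-[3-fluoro-5-(methoxymethoxy)phenyl]-5,5-dimethyl-1,3,2-dioxaborinane F9.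
   - F9 would serve as the aryl donor in the known copper–NHC-catalysed asymmetric SN2′ arylation of γ,γ-disubstituted allyl phosphates with arylboronates (CuCl, chiral imidazolinium-derived NHC of the sense giving the S centre, NaOMe, THF, 30 °C) to give 7.

3. Step 10. Acid may add methanol to the trisubstituted alkenes or trigger cation–olefin cyclisation, and the electron-rich product may oxidise in air during a slow deprotection. The fallback sets out from 22 and returns at 23, and replaces protic solvolysis by a buffered silyl-transfer sequence.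
   - TMSOTf and 2,2′-bipyridyl (CH2Cl2, 0 °C) would convert both aryl MOM ethers into aryl trimethylsilyl ethers and silylate the free hydroxyl, giving the tris(trimethylsilyl) ether of the target F10.
   - Hydrolysis of F10 with water under neutral conditions would give 23.

**Further compounds**

F1 | step 9 | 3,5-dibromophenol | Oc1cc(Br)cc(Br)c1
F2 | step 9 | 1,3-dibromo-5-(methoxymethoxy)benzene | COCOc1cc(Br)cc(Br)c1
F3 | step 9 | 3-bromo-5-(methoxymethoxy)phenyllithium | [Li]c1cc(Br)cc(OCOC)c1
F4 | step 9 | [3-bromo-5-(methoxymethoxy)phenyl]diethylaluminium | CC[Al](CC)c1cc(Br)cc(OCOC)c1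
F5 | step 9 | 1-bromo-3-(methoxymethoxy)-5-[(3S,6E)-3,7,11-trimethyldodeca-1,6,10-trien-3-yl]benzene | COCOc1cc(Br)cc([C@](C)(C=C)CC/C=C(\C)CCC=C(C)C)c1
F6 | step 9 | 1-(methoxymethoxy)-3-{2-(methoxymethoxy)-4-[(3R,6E)-3,7,11-trimethyldodeca-1,6,10-trien-3-yl]phenoxy}-5-[(3S,6E)-3,7,11-trimethyldodeca-1,6,10-trien-3-yl]benzene | C=C[C@@](C)(CC/C=C(\C)CCC=C(C)C)c1ccc(Oc2cc([C@](C)(C=C)CC/C=C(\C)CCC=C(C)C)cc(OCOC)c2)c(OCOC)c1
F7 | step 9 | C6′-lithio derivative of F6 | C=C[C@@](C)(CC/C=C(\C)CCC=C(C)C)c1ccc(Oc2cc([C@](C)(C=C)CC/C=C(\C)CCC=C(C)C)cc(OCOC)c2[Li])c(OCOC)c1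
F8 | step 9 | lithium trimethoxy(aryl)borate at C6′ of F6 | C=C[C@@](C)(CC/C=C(\C)CCC=C(C)C)c1ccc(Oc2cc([C@](C)(C=C)CC/C=C(\C)CCC=C(C)C)cc(OCOC)c2[B-](OC)(OC)OC)c(OCOC)c1.[Li+]
F9 | step 3 | 2-[3-fluoro-5-(methoxymethoxy)phenyl]-5,5-dimethyl-1,3,2-dioxaborinane | COCOc1cc(F)cc(B2OCC(C)(C)CO2)c1
F10 | step 10 | tris(trimethylsilyl) ether of the target | C=C[C@@](C)(CC/C=C(\C)CCC=C(C)C)c1ccc(Oc2cc([C@](C)(C=C)CC/C=C(\C)CCC=C(C)C)cc(O[Si](C)(C)C)c2O[Si](C)(C)C)c(O[Si](C)(C)C)c1
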